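The vessel is closed and stirred, and it holds a solid that enters solution with time and an enzyme that works on what has dissolved. What we watch is the product, as a fraction of the solid charged.

| setting | amber | blue | flask |
|---|---|---|---|
| solid substrate | 0.50 mM | 0.50 mM | 0.50 mM |
| free enzyme | 0.050 µM | 0.050 µM | 0.050 µM |
| temperature | 25 °C | 31 °C | 25 °C |
| remark | the very flask that is asked about, followed so far | run made earlier |  |
| time |  |  | 30 min |

- amber (time / min: product / %): 2.50: 26.5; 4.00: 26.9; 6.00: 26.0; 10.0: 25.8; 20.0: 25.0; 30.0: 25.6
- blue (time / min: product / %): 2.50: 8.5; 4.00: 9.6; 6.00: 9.4; 10.0: 8.0; 20.0: 9.5; 30.0: 8.8

(each reading ± 0.5 percentage points)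

- east: change nothing and wait 30 min more
- north: at 30 min raise the temperature by 10 K, then wait 30 min
- west: at 30 min add free enzyme, 100 % of the amount charged, then wait 30 min
- north-east: at 30 min take out 90 % of the product then present, then wait 30 min

- given per volume of solution although it is solid: solid substrate
- product taken out counts as made
- the numbers in the tables scatter with a standard deviation of 0.5 percentage points
- at the start none of the solid substrate is in solution
- additions bring no volume worth counting

- product, in percent of the solid substrate first charged, at 30 min
- the remedy with the largest gain of product, or "none" below 2 percentage points (east / north / west / north-east / none)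
- product present, with what was taken out counted in, in percent of the solid substrate first charged, after west
- product present, with what was taken out counted in, in percent of the solid substrate first charged, after north-east

Amber and blue look alike, with equal charges, and differ in temperature: amber stands at 25 °C, blue at 31 °C. Both are flat from the first reading at 2.50 min to the last at 30.0 min, amber around 26.0 % and blue around 8.97 %. Amber stops with 74.0 % of its charge unreacted, so we do not read the stop as a lack of solid.

We follow one enzyme molecule. At each round it comes to a fork: it goes on to another round, or it dies. Over a whole life this gives the turnovers per enzyme, the total turnover number, which is product made divided by enzyme charged. We read it as 2600 for amber and 897 for blue. Blue's enzyme thus makes 2.90 times fewer rounds than amber's, so in our reading warmth tilts the fork towards dying, and each flask ends where its enzyme's life ends.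

Amber's enzyme then looks finished at 30 min, so we expect nothing from waiting, heating or taking out product, and we keep 26.0 % for now and for north-east. Fresh enzyme brings new lives. The first charge began with nothing dissolved, while the second meets a solution already fed, so we reckon on 52.0 % or somewhat above after west.

The forecast gives 26 % now, west as best, 52 % after west and 26 % after north-east, saying “Fresh enzyme, equal to the original charge, should make another 26% or so”.

The flask gives 25.9 %, and west is best with a gain of 39 percentage points, against 0 points, 0 points and 0 points for east, north and north-east. After west stand 65.2 %, after north-east 25.9 %.

    solid substrate ⇌ starting material, rate k1*(cs1 - [starting material]) while solid is left; crystals form when [starting material] > cs1 (solubility = 0.0910 mM, k = 0.180 /s)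
    complex ⇌ free enzyme + product (K = 6.00 × 10⁻⁴ M, k = 400 /s, Ea = 63.0 kJ/mol, ΔH = 24.0 kJ/mol)
    free enzyme → unfolded enzyme (k = 0.00430 /s, Ea = 261 kJ/mol)
    starting material + free enzyme ⇌ complex (K = 58000 /M, k = 5.80 × 10⁷ /M/s, Ea = 14.0 kJ/mol, ΔH = −66.0 kJ/mol)
    free enzyme → spent catalyst (k = 0.240 /s, Ea = 71.0 kJ/mol)
    (constants at 25 °C)

At 0.179 min in the flask, each step taken net, starting material was still being made 1.62 times faster than it was used up, and of the turnover up to 30 min half of the dissolving was done by 0.180 min and half of the product making by 0.217 min. At 30.0 min the flask holds 18.2 % as starting material, and the west charge made 3940 turnovers per enzyme against the 2600 read for the first, while the neighbour flask charged with 1.2 × 10⁻⁵ mM of free enzyme reaches 8.20 %, which is 3420 turnovers per enzyme.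

The numbers in the tables were computed for an exercise.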